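**Plan**
- Retrosynthesis: the 5- and 7-hydroxyls are masked as 5-OMe and 7-OBn. Ring C is then opened at O1–C8a and the C5–O bond is cut in the same operation, giving an open-chain 1,3-diketone with bromine at both ring A positions ortho to the acyl group. The diketone is cut at C3–C4 into an aroyl chloride (ring A plus C4) and the methyl ketone of ring B (C2, C3).
- Enabling feature: C4a, C6, C7 and C8 carry the pattern of a syringyl unit (C4a para to the C7 oxygen, methoxy groups at C6 and C8). C5 and C8a are the two mirror-related carbons ortho to C4a, so a symmetric 2,6-dibromosyringoyl group supplies all of ring A and either bromine can become C8a.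
- Forward: rings A and B are bought (syringic acid, 3,4,5-trimethoxyacetophenone) and joined by enolate C-acylation (C3–C4). Ring C is the only ring made, by copper-mediated O1–C8a closure, and the same flask then installs the C5 oxygen. One Lewis-acid step frees both phenols.
- Stereochemistry: the target has no stereocentre and no configured double bond, so nothing has to be controlled.

Key step: step 5

Assumption: the two stages of step 5 run in one flask without intermediate work-up and are counted as one step. Flavone numbering (O1, C2–C4, C4a, C5–C8, C8a; ring A benzo, ring C pyranone, ring B the 2-aryl group) is used throughout, and diketone 8 is drawn in the diketo form although it will be largely enolised.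

Step 1
Reactants: 1 syringic acid; 2 benzyl bromide
Product: 4 4-(benzyloxy)-3,5-dimethoxybenzoic acid, via benzyl ester 3 (not isolated)
Conditions: BnBr (2.3 equiv), K2CO3, DMF, 60 °C; then NaOH, H2O/MeOH, 70 °C; then aq. HCl
Reagents that add atoms: benzyl bromide, BrCc1ccccc1; sodium hydroxide, [Na+].[OH-]
Why: Williamson alkylation of the phenoxide and carboxylate followed by saponification of the benzyl ester is the routine way to O-benzyl syringic acid, and the aryl benzyl ether is inert to aqueous NaOH.

Step 2
Reactants: 4 4-(benzyloxy)-3,5-dimethoxybenzoic acid
Product: 5 4-(benzyloxy)-2,6-dibromo-3,5-dimethoxybenzoic acid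
Conditions: Br2 (2.5 equiv), NaOAc, AcOH, 20 → 50 °C
Reagents that add atoms: bromine, BrBr
Why: Electrophilic aromatic bromination should take both remaining ring positions, each ortho to one methoxy group and para to the other, while the acetate buffer removes HBr from the benzyl ether and the unactivated benzyl phenyl ring does not compete.

Step 3
Reactants: 5 4-(benzyloxy)-2,6-dibromo-3,5-dimethoxybenzoic acid
Product: 6 4-(benzyloxy)-2,6-dibromo-3,5-dimethoxybenzoyl chloride
Conditions: (COCl)2, DMF (cat.), CH2Cl2, 0 °C → rt; evaporated and used crude
Reagents that add atoms: oxalyl chloride, O=C(Cl)C(=O)Cl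
Why: Acid chloride formation through the Vilsmeier-type chloroiminium species works even for di-ortho-substituted benzoic acids under cold, non-aqueous conditions that aryl bromides and the benzyl ether tolerate.

Step 4
Reactants: 6 4-(benzyloxy)-2,6-dibromo-3,5-dimethoxybenzoyl chloride; 7 3,4,5-trimethoxyacetophenone
Product: 8 1-[4-(benzyloxy)-2,6-dibromo-3,5-dimethoxyphenyl]-3-(3,4,5-trimethoxyphenyl)propane-1,3-dione
Conditions: 7 (2.2 equiv), LiN(SiMe3)2 (2.2 equiv), THF, −78 °C; then 6, −78 → 0 °C; aq. NH4Cl
Reagents that add atoms: none
Why: Claisen-type C-acylation of a preformed lithium enolate by an aroyl chloride is the usual entry to 1-(2-haloaryl)-1,3-diketones, and the second equivalent of enolate deprotonates the product so that it is not acylated again.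

Step 5
Reactants: 8 1-[4-(benzyloxy)-2,6-dibromo-3,5-dimethoxyphenyl]-3-(3,4,5-trimethoxyphenyl)propane-1,3-dione
Product: 10 7-(benzyloxy)-5,6,8-trimethoxy-2-(3,4,5-trimethoxyphenyl)-4H-chromen-4-one, via 5-bromoflavone 9 (not isolated)
Conditions: CuI (10 mol %), 1,10-phenanthroline (20 mol %), NaOMe (1.05 equiv), DMF, 90 °C; then NaOMe (5 equiv, in MeOH), 110 °C, same flask; aq. NH4Cl
Reagents that add atoms: sodium methoxide, [Na+].[O-]C
Why: The sodium diketonate of 8 binds phenanthroline-ligated monovalent copper, the metal inserts into one ortho C–Br bond to give a trivalent aryl copper enolate, and C–O reductive elimination from the enolate oxygen on the ring B side forms O1–C8a; the methoxide added afterwards gives a copper methoxide that repeats oxidative addition and reductive elimination at the remaining C5–Br bond, which the peri C4 carbonyl activates and directs. The closest known reactions are the copper-catalysed intramolecular Ullmann O-arylation of 1-(2-bromoaryl)-1,3-diketones to flavones and the Ullmann methoxylation of aryl bromides with NaOMe, both established on these bond types and here run one after the other with the same catalyst. Ring C closes in a 6-exo-trig sense by attack of oxygen on the ipso carbon, and closure through the central enolate carbon is excluded because it would give a four-membered ring. No stereocentre is formed. Ring closure must precede attack of methoxide on the bromines, which is secured by having only the one equivalent of base that makes the enolate present in the first stage, and no regiocontrol is needed because the two bromines of 8 are related by the mirror plane of the aryl ring. Benzyl and methyl ethers are inert to NaOMe, and any 5-hydroxy by-product from adventitious hydroxide would converge on the target in step 6.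

Step 6
Reactants: 10 7-(benzyloxy)-5,6,8-trimethoxy-2-(3,4,5-trimethoxyphenyl)-4H-chromen-4-one
Product: 11 5,7-dihydroxy-6,8,3',4',5'-pentamethoxyflavone
Conditions: BCl3 (4 equiv), C6HMe5 (3 equiv), CH2Cl2, −78 → 0 °C; then MeOH, aq. HCl
Reagents that add atoms: none
Why: Lewis-acid ether cleavage with BCl3 removes the aryl benzyl ether at low temperature (pentamethylbenzene traps the benzyl cation) and, through the six-membered boron chelate with the C4 carbonyl, cleaves only the C5 methyl ether, while the other five methoxy groups should survive the cold, short exposure.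

**Compound list**
1 | syringic acid (4-hydroxy-3,5-dimethoxybenzoic acid) | COc1cc(C(=O)O)cc(OC)c1O | starting material
2 | benzyl bromide | BrCc1ccccc1 | starting material
3 | benzyl 4-(benzyloxy)-3,5-dimethoxybenzoate | COc1cc(C(=O)OCc2ccccc2)cc(OC)c1OCc1ccccc1 | intermediate
4 | 4-(benzyloxy)-3,5-dimethoxybenzoic acid | COc1cc(C(=O)O)cc(OC)c1OCc1ccccc1 | intermediate
5 | 4-(benzyloxy)-2,6-dibromo-3,5-dimethoxybenzoic acid | COc1c(Br)c(C(=O)O)c(Br)c(OC)c1OCc1ccccc1 | intermediate
6 | 4-(benzyloxy)-2,6-dibromo-3,5-dimethoxybenzoyl chloride | COc1c(Br)c(C(=O)Cl)c(Br)c(OC)c1OCc1ccccc1 | intermediate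
7 | 3,4,5-trimethoxyacetophenone | CC(=O)c1cc(OC)c(OC)c(OC)c1 | starting material
8 | 1-[4-(benzyloxy)-2,6-dibromo-3,5-dimethoxyphenyl]-3-(3,4,5-trimethoxyphenyl)propane-1,3-dione | COc1cc(C(=O)CC(=O)c2c(Br)c(OC)c(OCc3ccccc3)c(OC)c2Br)cc(OC)c1OC | intermediate
9 | 7-(benzyloxy)-5-bromo-6,8-dimethoxy-2-(3,4,5-trimethoxyphenyl)-4H-chromen-4-one | O=c1cc(-c2cc(OC)c(OC)c(OC)c2)oc2c(OC)c(OCc3ccccc3)c(OC)c(Br)c12 | intermediate
10 | 7-(benzyloxy)-5,6,8-trimethoxy-2-(3,4,5-trimethoxyphenyl)-4H-chromen-4-one | O=c1cc(-c2cc(OC)c(OC)c(OC)c2)oc2c(OC)c(OCc3ccccc3)c(OC)c(OC)c12 | intermediate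
11 | 5,7-dihydroxy-6,8-dimethoxy-2-(3,4,5-trimethoxyphenyl)-4H-chromen-4-one (5,7-dihydroxy-6,8,3',4',5'-pentamethoxyflavone) | COc1cc(-c2cc(=O)c3c(O)c(OC)c(O)c(OC)c3o2)cc(OC)c1OC | target

**Step count and risks**
Total steps: 6. Longest linear sequence: 6 steps (1 → 4 → 5 → 6 → 8 → 10 → 11); ketone 7 is bought.

Step 5. What may go wrong: in the hot methoxide stage the C5 bromine may be lost by copper-mediated reduction, or methoxide may cleave the diketonate (retro-Claisen) or open ring C faster than C–O coupling occurs. Fallback: setting out from 8, the ring would be closed alone under the carbonate conditions usual for this cyclisation (CuI, 1,10-phenanthroline, K2CO3, DMF, 100 °C) and the 5-bromoflavone 9 isolated. Its C5–Br bond would then be converted into C5–OMe by a palladium-catalysed Buchwald–Hartwig etherification with methanol (Pd2(dba)3, tBuBrettPhos, Cs2CO3, toluene/MeOH, 80 °C). This zerovalent palladium cycle needs no free methoxide at high temperature. It gives 10, where the route is rejoined, and makes no compound outside the list.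

Step 4. What may go wrong: O-acylation of the enolate, or slow attack at the acyl carbon flanked by two bromines, so that enol ester and self-condensation products of 7 accumulate. Fallback: the polarity of the Claisen coupling would be reversed. Setting out from 6, MeMgBr with catalytic Fe(acac)3 (THF, −78 °C) should give the methyl ketone 1-[4-(benzyloxy)-2,6-dibromo-3,5-dimethoxyphenyl]ethan-1-one F1. Its lithium enolate (LiN(SiMe3)2, THF, −78 °C), formed at the unhindered methyl group, would then be acylated by commercial 3,4,5-trimethoxybenzoyl chloride (COc1cc(C(=O)Cl)cc(OC)c1OC), an unhindered electrophile, returning to the route at 8.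

Step 6. What may go wrong: loss of further methyl ethers once boron is bound (at C6 next to the chelated C5 oxygen, or at the crowded central methoxy group of ring B), or transfer of the benzyl cation to ring B. Fallback: the two deprotections would be separated and done without boron. Setting out from 10, hydrogenolysis (H2, Pd/C, EtOAc/MeOH, rt) should give 7-hydroxy-5,6,8-trimethoxy-2-(3,4,5-trimethoxyphenyl)-4H-chromen-4-one F2. Chelation-selective 5-O-demethylation with AlCl3 in MeCN (50 °C, then aq. HCl) would then lead to 11.

**Further compounds**
F0 | step 5 | none | none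
F1 | step 4 | 1-[4-(benzyloxy)-2,6-dibromo-3,5-dimethoxyphenyl]ethan-1-one | CC(=O)c1c(Br)c(OC)c(OCc2ccccc2)c(OC)c1Br
F2 | step 6 | 7-hydroxy-5,6,8-trimethoxy-2-(3,4,5-trimethoxyphenyl)-4H-chromen-4-one | O=c1cc(-c2cc(OC)c(OC)c(OC)c2)oc2c(OC)c(O)c(OC)c(OC)c12
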